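**Retrosynthetic overview**

1. Target 9 is a single ring: a saturated 33-membered lactone with no stereocentre (numbering: C1 lactone carbonyl, C2–C31 methylenes, C32 the OCH2 carbon). The plan rests on the unbranched, unfunctionalised run C3–C31 of that ring, which lets four of its carbons, C13–C16, be carried as a conjugated diyne until the last step.
2. 9 ⇒ 8 (ring diyne C13≡C14–C15≡C16) by exhaustive hydrogenation.
3. 8 ⇒ 7 by cutting the sp–sp bond C14–C15: the only ring is closed by oxidative coupling of two terminal alkynes with Cu(OAc)2 in pyridine.
4. 7 ⇒ acid 3 (C1–C14) + alcohol 6 (C15–C32) at the ester C1–O bond; 3 and 6 ⇒ ω-bromo acids 1 and 4 + lithium acetylide 2.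

Key step: step 5

**Route**

Step 1
Reactants: 1 12-bromododecanoic acid; 2 lithium acetylide ethylenediamine complex (LiC≡CH·H2NCH2CH2NH2)
Product: 3 tetradec-13-ynoic acid
Conditions: 2 (3 equiv), DMSO, 10 °C → rt, 16 h; then 1 M HCl
Reagents that add atoms: none
Why: SN2 alkylation of lithium acetylide by the primary bromide in DMSO, in which the first equivalent of 2 only converts the acid into its inert lithium carboxylate and the excess suppresses a second alkylation of the product alkyne.

Step 2
Reactants: 4 16-bromohexadecanoic acid; 2 lithium acetylide ethylenediamine complex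
Product: 5 octadec-17-ynoic acid
Conditions: 2 (3 equiv), DMSO, rt, 24 h; then 1 M HCl
Reagents that add atoms: none
Why: The same SN2 acetylide alkylation of a primary ω-bromo carboxylate as in step 1, which should extend the C16 chain by the two alkyne carbons.

Step 3
Reactants: 5 octadec-17-ynoic acid
Product: 6 octadec-17-yn-1-ol
Conditions: LiAlH4 (2 equiv), THF, 0 °C → rt; H2O, 15% NaOH, H2O
Reagents that add atoms: none
Why: LiAlH4 reduction of a carboxylic acid to the primary alcohol, in which the isolated terminal alkyne is at most deprotonated and is not hydroaluminated at or below room temperature.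

Step 4
Reactants: 3 tetradec-13-ynoic acid; 6 octadec-17-yn-1-ol
Product: 7 octadec-17-yn-1-yl tetradec-13-ynoate
Conditions: DCC (1.1 equiv), DMAP (0.1 equiv), CH2Cl2, 0 °C → rt
Reagents that add atoms: none
Why: Steglich esterification, in which DCC activates acid 3 as the O-acylisourea, DMAP relays the acyl group to the unhindered primary alcohol 6, and both terminal alkynes are spectators.

Step 5
Reactants: 7 octadec-17-yn-1-yl tetradec-13-ynoate
Product: 8 oxacyclotritriaconta-14,16-diyn-2-one (33-membered lactone with the diyne C13≡C14–C15≡C16)
Conditions: Cu(OAc)2 (10 equiv), pyridine, 60 °C; 7 in pyridine added by syringe pump over 36 h (final ca. 1 mM); aq. HCl work-up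
Reagents that add atoms: none
Why: Intramolecular Eglinton oxidative coupling: pyridine-assisted metalation of both terminal C–H bonds gives RC≡CCu species, which excess Cu(OAc)2 (divalent copper) oxidises so that the two alkynyl termini join to form the C14–C15 bond, the copper leaving as monovalent CuOAc. The closest known reaction type is the Eglinton (Glaser-type) macrocyclisation of α,ω-diynes, established for large-ring 1,3-diyne lactones. The single 33-membered ring is closed end to end through the sp–sp bond with both triple bonds endocyclic, and the linear C12–C17 rod is accommodated without strain at this ring size. No stereocentre is formed, so the only selectivity needed is ring closure over chain-to-chain coupling, which slow addition of 7 into a large excess of Cu(OAc)2 secures by keeping the concentration of free diyne very low. The ester is inert to Cu(OAc)2 in pyridine and the alkynes need no protection.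

Step 6
Reactants: 8 oxacyclotritriaconta-14,16-diyn-2-one
Product: 9 oxacyclotritriacontan-2-one (target)
Conditions: H2 (1 atm), 10% Pd/C, EtOAc/THF, rt
Reagents that add atoms: none
Why: Heterogeneous catalytic hydrogenation, in which four equivalents of H2 saturate the conjugated diyne (C13–C16) while the aliphatic lactone, lacking any allylic or benzylic C–O bond, is untouched and no stereocentre arises.

**Compound list**

1 | 12-bromododecanoic acid | OC(=O)CCCCCCCCCCCBr | starting material
2 | lithium acetylide ethylenediamine complex | [Li]C#C.NCCN | starting material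
3 | tetradec-13-ynoic acid | C#CCCCCCCCCCCCC(=O)O | intermediate
4 | 16-bromohexadecanoic acid | OC(=O)CCCCCCCCCCCCCCCBr | starting material
5 | octadec-17-ynoic acid | C#CCCCCCCCCCCCCCCCC(=O)O | intermediate
6 | octadec-17-yn-1-ol | C#CCCCCCCCCCCCCCCCCO | intermediate
7 | octadec-17-yn-1-yl tetradec-13-ynoate | C#CCCCCCCCCCCCC(=O)OCCCCCCCCCCCCCCCCC#C | intermediate
8 | oxacyclotritriaconta-14,16-diyn-2-one | O=C1CCCCCCCCCCCC#CC#CCCCCCCCCCCCCCCCCO1 | intermediate
9 | oxacyclotritriacontan-2-one (dotriacontan-32-olide) | O=C1CCCCCCCCCCCCCCCCCCCCCCCCCCCCCCCO1 | target

**Summary**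

Total step count: 6. Longest linear sequence: 5 steps (steps 2, 3, 4, 5, 6; 4 → 5 → 6 → 7 → 8 → 9).

Steps most likely to fail:

1. Step 5. Chain-to-chain coupling may outrun ring closure if the stationary concentration of 7 is not low enough, giving linear and cyclic oligomers (chiefly the 66-membered cyclic dimer) at the expense of 8. The fallback sets out from 6 (with 3 as partner) and comes back at 8; it forms the C14–C15 bond intermolecularly and closes the ring at the ester instead. Alkynol 6 is brominated at its alkyne terminus (NBS, cat. AgNO3, acetone) to 18-bromooctadec-17-yn-1-ol F1. Cadiot–Chodkiewicz cross-coupling of F1 with acid 3 (cat. CuCl, NH2OH·HCl, n-BuNH2, H2O/MeOH/THF, 0 °C → rt) should give 32-hydroxydotriaconta-13,15-diynoic acid F2. Yamaguchi macrolactonisation of F2 (2,4,6-trichlorobenzoyl chloride, Et3N, THF; then slow addition to DMAP in toluene, 80 °C) should then give 8.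

2. Step 2. The lithium salt of the C16 bromo acid may separate from DMSO as a soap, so that displacement becomes slow and heterogeneous; proton transfer from the product alkyne to the acetylide followed by a second alkylation, and E2 loss of HBr, would then compete. The fallback sets out from 4 and comes back at 6, bypassing 5 and step 3; it uses a silyl-capped acetylide on a non-ionic, THF-soluble substrate. Acid 4 is reduced with BH3·THF to 16-bromohexadecan-1-ol F3 and silylated (TBSCl, imidazole, DMF) to [(16-bromohexadecyl)oxy](tert-butyl)dimethylsilane F4. Alkylation with lithium (trimethylsilyl)acetylide (Me3SiC≡CH, n-BuLi, THF/DMPU, −78 °C → rt) should give tert-butyldimethyl{[18-(trimethylsilyl)octadec-17-yn-1-yl]oxy}silane F5, and TBAF in THF removes both silyl groups to give 6.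

3. Step 1. The displacement may stall through aggregation of the lithium carboxylate of 1, leaving bromo acid that is hard to separate from 3 by crystallisation. The fallback sets out from 1 and comes back at 3; it moves the C–C bond formation to the alcohol oxidation level. Acid 1 is reduced with BH3·THF to 12-bromododecan-1-ol F6, which with 2 (2.5 equiv, DMSO, rt) should give tetradec-13-yn-1-ol F7 by way of the soluble lithium alkoxide. Oxidation with cat. TEMPO and PhI(OAc)2 in MeCN/H2O then returns acid 3.

**Further compounds**

F1 | step 5 | 18-bromooctadec-17-yn-1-ol | BrC#CCCCCCCCCCCCCCCCCO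
F2 | step 5 | 32-hydroxydotriaconta-13,15-diynoic acid | OC(=O)CCCCCCCCCCCC#CC#CCCCCCCCCCCCCCCCCO
F3 | step 2 | 16-bromohexadecan-1-ol | OCCCCCCCCCCCCCCCCBr
F4 | step 2 | [(16-bromohexadecyl)oxy](tert-butyl)dimethylsilane | CC(C)(C)[Si](C)(C)OCCCCCCCCCCCCCCCCBr
F5 | step 2 | tert-butyldimethyl{[18-(trimethylsilyl)octadec-17-yn-1-yl]oxy}silane | CC(C)(C)[Si](C)(C)OCCCCCCCCCCCCCCCCC#C[Si](C)(C)C
F6 | step 1 | 12-bromododecan-1-ol | OCCCCCCCCCCCCBr
F7 | step 1 | tetradec-13-yn-1-ol | C#CCCCCCCCCCCCCO
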